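**Strategy.** The 1,2-dioxane (numbered O1, O2, C3 the CH carbon, C4, C5, C6 the quaternary carbon) is disconnected at C3–C4 and O1–C6. The key step exploits the 1,3-relationship of C4 and C6: the C4–C5–C6 unit is stored as a strained 1-methyl-1-alkylcyclopropane, the C3–O2–O1 unit as a Roche-ester-derived silyl peroxyacetal. SnCl4 generates a peroxycarbenium ion that opens the cyclopropane σ-bond and the resulting C6 cation is closed by the peroxide oxygen, a formal [3+3] annulation setting C3 and C6. The cyclopropane already carries an E-enoate; Sharpless epoxidation, Wittig extension and diimide reduction then complete the epoxide side chain.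

Key step: step 9

Remark: the ring numbering of the overview is used in all names; a 1,1-dialkylcyclopropane is assumed to be nucleophilic enough to intercept a peroxycarbenium ion at or below −40 °C.

**Step 1**
Reactants: 1 methyl (S)-3-hydroxy-2-methylpropanoate
Product: 2 methyl (S)-3-(tert-butyldiphenylsilyloxy)-2-methylpropanoate
Conditions: TBDPSCl, imidazole, DMF, 0 °C to rt
Reagents that add atoms: tert-butyl(chloro)diphenylsilane, CC(C)(C)[Si](Cl)(c1ccccc1)c1ccccc1
Why: Imidazole-promoted silylation (silyl ether protection) of the primary alcohol; the bulky, non-chelating ether should later support Felkin–Anh control and survive SnCl4 at low temperature.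

**Step 2**
Reactants: 2 methyl (S)-3-(tert-butyldiphenylsilyloxy)-2-methylpropanoate
Product: 3 (S)-3-(tert-butyldiphenylsilyloxy)-2-methylpropanal
Conditions: iBu2AlH (1.1 equiv), CH2Cl2, −78 °C; MeOH, then aq. potassium sodium tartrate
Reagents that add atoms: none
Why: DIBAL-H partial reduction stops at the aluminium hemiacetal, which releases the aldehyde only on work-up, so the α-stereocentre should stay intact.

**Step 3**
Reactants: 3 (S)-3-(tert-butyldiphenylsilyloxy)-2-methylpropanal
Product: 4 (R)-tert-butyl[(2-methylbut-3-en-1-yl)oxy]diphenylsilane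
Conditions: Ph3PCH3Br, KN(SiMe3)2, THF, −78 to 0 °C
Reagents that add atoms: methyltriphenylphosphonium bromide, C[P+](c1ccccc1)(c1ccccc1)c1ccccc1.[Br-]
Why: Wittig methylenation at low temperature should be faster than enolisation of the α-centre by the ylide.

**Step 4**
Reactants: 4 (R)-tert-butyl[(2-methylbut-3-en-1-yl)oxy]diphenylsilane
Product: 6 tert-butyl{[(2S)-3-hydroperoxy-3-methoxy-2-methylpropyl]oxy}diphenylsilane (epimers at the acetal carbon), via carbonyl oxide 5 (not isolated)
Conditions: O3, CH2Cl2/MeOH, −78 °C; N2 purge, no reductive work-up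
Reagents that add atoms: ozone, [O-][O+]=O; methanol, CO
Why: Ozonolysis in methanol (Criegee mechanism) should cleave the primary ozonide to formaldehyde and the more substituted carbonyl oxide 5, which methanol traps as the α-methoxy hydroperoxide; the acetal epimers do not matter because this carbon becomes planar in step 9.

**Step 5**
Reactants: 6 tert-butyl{[(2S)-3-hydroperoxy-3-methoxy-2-methylpropyl]oxy}diphenylsilane
Product: 7 tert-butyl{[(2S)-3-methoxy-2-methyl-3-(triethylsilylperoxy)propyl]oxy}diphenylsilane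
Conditions: Et3SiCl, imidazole, DMF, 0 °C
Reagents that add atoms: chlorotriethylsilane, CC[Si](Cl)(CC)CC
Why: O-Silylation of the hydroperoxide gives the silyl peroxyacetal, a known type of peroxycarbenium precursor whose silyl group can later leave from the distal oxygen.

**Step 6**
Reactants: 8 4-methylpent-4-en-1-ol
Product: 9 3-(1-methylcyclopropyl)propan-1-ol
Conditions: Et2Zn, CH2I2, CH2Cl2, 0 °C to rt
Reagents that add atoms: diiodomethane, ICI
Why: Furukawa-modified Simmons–Smith cyclopropanation of the electron-rich 1,1-disubstituted alkene, assisted by the zinc alkoxide of the free hydroxyl.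

**Step 7**
Reactants: 9 3-(1-methylcyclopropyl)propan-1-ol
Product: 10 3-(1-methylcyclopropyl)propanal
Conditions: Dess–Martin periodinane, NaHCO3, CH2Cl2, rt
Reagents that add atoms: none
Why: Dess–Martin oxidation under buffered, non-acidic conditions should leave the cyclopropane intact.

**Step 8**
Reactants: 10 3-(1-methylcyclopropyl)propanal; 11 ethyl 2-(triphenylphosphoranylidene)propanoate
Product: 12 ethyl (2E)-2-methyl-5-(1-methylcyclopropyl)pent-2-enoate
Conditions: CH2Cl2, rt to 40 °C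
Reagents that add atoms: none
Why: Wittig olefination with the stabilised α-methyl ylide should give the E-trisubstituted enoate, which fixes the later trans arrangement of the two epoxide chains.

**Step 9**
Reactants: 7 tert-butyl{[(2S)-3-methoxy-2-methyl-3-(triethylsilylperoxy)propyl]oxy}diphenylsilane; 12 ethyl (2E)-2-methyl-5-(1-methylcyclopropyl)pent-2-enoate
Product: 15 (3S,6R)-3-[(2S)-1-(tert-butyldiphenylsilyloxy)propan-2-yl]-6-[(3E)-5-ethoxy-4-methyl-5-oxopent-3-en-1-yl]-6-methyl-1,2-dioxane, via peroxycarbenium ion 13 (not isolated), via tertiary carbocation 14 (not isolated)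
Conditions: SnCl4 (2.2 equiv), 12 (3 equiv), CH2Cl2, −78 to −40 °C
Reagents that add atoms: none
Why: Proposed new method: SnCl4 abstracts methoxide from 7 to give peroxycarbenium ion 13, the unhindered CH2 corner of the cyclopropane σ-bond of 12 attacks its carbon with release of ring strain to give the tertiary cation 14, and the distal silylated peroxide oxygen captures this cation with loss of Et3SiCl (formal [3+3] annulation). The closest known reaction types are the SnCl4-mediated [3+2] annulation of silyl peroxyketals with alkenes to 1,2-dioxolanes and the Hosomi–Sakurai allylation of peroxycarbenium ions, joined here to the electrophilic corner opening of 1,1-dialkylcyclopropanes (homo-Prins reactivity). The dioxane closes by six-membered capture of a planar carbocation by oxygen, which breaks no π-bond and so has no Baldwin constraint, through a chair transition state. C3 is set by Felkin–Anh attack on 13, in which CH2OTBDPS of the Roche centre stands anti to the incoming nucleophile and the non-chelating silyl ether excludes chelation, giving the 2,3-syn arrangement of the target. C6 is set in the ring closure, where the C3 side chain and the longer C6 chain should sit equatorial and the methyl group axial; this preference is expected to be modest, because methyl and a primary alkyl chain differ little in size. The step needs the cyclopropane to outcompete the alkene of 12, which its conjugation with the SnCl4-bound ester secures, and ring closure to outrun chloride capture or proton loss, which the six-membered geometry at low temperature favours.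

**Step 10**
Reactants: 15 (3S,6R)-3-[(2S)-1-(tert-butyldiphenylsilyloxy)propan-2-yl]-6-[(3E)-5-ethoxy-4-methyl-5-oxopent-3-en-1-yl]-6-methyl-1,2-dioxane
Product: 16 (3S,6R)-3-[(2S)-1-(tert-butyldiphenylsilyloxy)propan-2-yl]-6-[(3E)-5-hydroxy-4-methylpent-3-en-1-yl]-6-methyl-1,2-dioxane
Conditions: iBu2AlH (2.5 equiv), CH2Cl2, −78 °C
Reagents that add atoms: none
Why: DIBAL-H 1,2-reduction of the enoate should give the E allylic alcohol, a dialkyl peroxide being expected to tolerate this hydride at −78 °C.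

**Step 11**
Reactants: 16 (3S,6R)-3-[(2S)-1-(tert-butyldiphenylsilyloxy)propan-2-yl]-6-[(3E)-5-hydroxy-4-methylpent-3-en-1-yl]-6-methyl-1,2-dioxane
Product: 17 (3S,6R)-3-[(2S)-1-(tert-butyldiphenylsilyloxy)propan-2-yl]-6-{2-[(2S,3S)-3-(hydroxymethyl)-3-methyloxiran-2-yl]ethyl}-6-methyl-1,2-dioxane
Conditions: Ti(OiPr)4 (cat.), diethyl L-(+)-tartrate (cat.), t-BuOOH, 4 Å molecular sieves, CH2Cl2, −20 °C
Reagents that add atoms: tert-butyl hydroperoxide, CC(C)(C)OO
Why: Sharpless asymmetric epoxidation delivers oxygen to one face of the E allylic alcohol under reagent control, the L-(+)-tartrate giving the (2S,3S)-epoxy alcohol, so both epoxide stereocentres are set together and the remote dioxane centres should have no influence.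

**Step 12**
Reactants: 17 (3S,6R)-3-[(2S)-1-(tert-butyldiphenylsilyloxy)propan-2-yl]-6-{2-[(2S,3S)-3-(hydroxymethyl)-3-methyloxiran-2-yl]ethyl}-6-methyl-1,2-dioxane
Product: 18 (3S,6R)-3-[(2S)-1-(tert-butyldiphenylsilyloxy)propan-2-yl]-6-{2-[(2S,3R)-3-formyl-3-methyloxiran-2-yl]ethyl}-6-methyl-1,2-dioxane
Conditions: Dess–Martin periodinane, NaHCO3, CH2Cl2, 0 °C to rt
Reagents that add atoms: none
Why: Dess–Martin oxidation gives an epoxy aldehyde that has no α-hydrogen and so cannot epimerise.

**Step 13**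
Reactants: 19 2,6,6-trimethylcyclohex-1-ene-1-carbaldehyde (β-cyclocitral)
Product: 20 (2,6,6-trimethylcyclohex-1-en-1-yl)methanol
Conditions: NaBH4, MeOH, 0 °C
Reagents that add atoms: none
Why: NaBH4 1,2-reduction of the hindered enal to the allylic alcohol.

**Step 14**
Reactants: 20 (2,6,6-trimethylcyclohex-1-en-1-yl)methanol
Product: 21 triphenyl[(2,6,6-trimethylcyclohex-1-en-1-yl)methyl]phosphonium bromide
Conditions: Ph3P·HBr, MeOH, rt
Reagents that add atoms: triphenylphosphine hydrobromide, [Br-].c1ccc(cc1)[PH+](c1ccccc1)c1ccccc1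
Why: Acid-mediated phosphonium salt formation, in which HBr ionises the allylic alcohol and Ph3P captures the allyl cation at its unhindered primary terminus.

**Step 15**
Reactants: 18 (3S,6R)-3-[(2S)-1-(tert-butyldiphenylsilyloxy)propan-2-yl]-6-{2-[(2S,3R)-3-formyl-3-methyloxiran-2-yl]ethyl}-6-methyl-1,2-dioxane; 21 triphenyl[(2,6,6-trimethylcyclohex-1-en-1-yl)methyl]phosphonium bromide
Product: 23 (3S,6R)-3-[(2S)-1-(tert-butyldiphenylsilyloxy)propan-2-yl]-6-methyl-6-{2-[(2S,3S)-3-methyl-3-[2-(2,6,6-trimethylcyclohex-1-en-1-yl)ethenyl]oxiran-2-yl]ethyl}-1,2-dioxane (E/Z mixture), via phosphorus ylide 22 (not isolated)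
Conditions: n-BuLi, THF, −78 to 0 °C; then 18, −78 °C to rt
Reagents that add atoms: none
Why: Wittig olefination with the semi-stabilised ylide 22 joins the cyclohexenyl unit at low temperature, where the ylide should not touch the peroxide or epoxide; the geometry of the new alkene is irrelevant because step 16 saturates it.

**Step 16**
Reactants: 23 (3S,6R)-3-[(2S)-1-(tert-butyldiphenylsilyloxy)propan-2-yl]-6-methyl-6-{2-[(2S,3S)-3-methyl-3-[2-(2,6,6-trimethylcyclohex-1-en-1-yl)ethenyl]oxiran-2-yl]ethyl}-1,2-dioxane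
Product: 24 (3S,6R)-3-[(2S)-1-(tert-butyldiphenylsilyloxy)propan-2-yl]-6-methyl-6-{2-[(2S,3S)-3-methyl-3-[2-(2,6,6-trimethylcyclohex-1-en-1-yl)ethyl]oxiran-2-yl]ethyl}-1,2-dioxane
Conditions: 2-nitrobenzenesulfonohydrazide, Et3N, CH2Cl2, rt
Reagents that add atoms: none
Why: Diimide reduction (concerted syn transfer of H2) should saturate only the 1,2-disubstituted alkene, since diimide does not reduce tetrasubstituted alkenes, O–O bonds or epoxides.

**Step 17**
Reactants: 24 (3S,6R)-3-[(2S)-1-(tert-butyldiphenylsilyloxy)propan-2-yl]-6-methyl-6-{2-[(2S,3S)-3-methyl-3-[2-(2,6,6-trimethylcyclohex-1-en-1-yl)ethyl]oxiran-2-yl]ethyl}-1,2-dioxane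
Product: 25 (2S)-2-[(3S,6R)-6-methyl-6-{2-[(2S,3S)-3-methyl-3-[2-(2,6,6-trimethylcyclohex-1-en-1-yl)ethyl]oxiran-2-yl]ethyl}-1,2-dioxan-3-yl]propan-1-ol
Conditions: Bu4NF, AcOH, THF, rt
Reagents that add atoms: none
Why: Fluoride-mediated desilylation buffered with acetic acid should free the primary alcohol without base-induced Kornblum–DeLaMare cleavage of the dioxane.

**Step 18**
Reactants: 25 (2S)-2-[(3S,6R)-6-methyl-6-{2-[(2S,3S)-3-methyl-3-[2-(2,6,6-trimethylcyclohex-1-en-1-yl)ethyl]oxiran-2-yl]ethyl}-1,2-dioxan-3-yl]propan-1-ol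
Product: 27 (2R)-2-[(3S,6R)-6-methyl-6-{2-[(2S,3S)-3-methyl-3-[2-(2,6,6-trimethylcyclohex-1-en-1-yl)ethyl]oxiran-2-yl]ethyl}-1,2-dioxan-3-yl]propanoic acid, via aldehyde 26 (not isolated)
Conditions: TEMPO (cat.), PhI(OAc)2, MeCN/aq. pH 7 phosphate buffer, 0 °C to rt
Reagents that add atoms: water, O
Why: TEMPO/PhI(OAc)2 oxidation (oxoammonium catalysis) should take the primary alcohol through aldehyde 26 and its hydrate to the acid at neutral pH, without chlorine-based oxidants that attack the tetrasubstituted alkene and without epimerising C2.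

**Compound list**

1 | methyl (S)-3-hydroxy-2-methylpropanoate | COC(=O)[C@@H](C)CO | starting material
2 | methyl (S)-3-(tert-butyldiphenylsilyloxy)-2-methylpropanoate | COC(=O)[C@@H](C)CO[Si](c1ccccc1)(c1ccccc1)C(C)(C)C | intermediate
3 | (S)-3-(tert-butyldiphenylsilyloxy)-2-methylpropanal | O=C[C@@H](C)CO[Si](c1ccccc1)(c1ccccc1)C(C)(C)C | intermediate
4 | (R)-tert-butyl[(2-methylbut-3-en-1-yl)oxy]diphenylsilane | C=C[C@@H](C)CO[Si](c1ccccc1)(c1ccccc1)C(C)(C)C | intermediate
5 | carbonyl oxide of aldehyde 3 | [O-][O+]=C[C@@H](C)CO[Si](c1ccccc1)(c1ccccc1)C(C)(C)C | intermediate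
6 | tert-butyl{[(2S)-3-hydroperoxy-3-methoxy-2-methylpropyl]oxy}diphenylsilane | COC(OO)[C@@H](C)CO[Si](c1ccccc1)(c1ccccc1)C(C)(C)C | intermediate
7 | tert-butyl{[(2S)-3-methoxy-2-methyl-3-(triethylsilylperoxy)propyl]oxy}diphenylsilane | COC(OO[Si](CC)(CC)CC)[C@@H](C)CO[Si](c1ccccc1)(c1ccccc1)C(C)(C)C | intermediate
8 | 4-methylpent-4-en-1-ol | C=C(C)CCCO | starting material
9 | 3-(1-methylcyclopropyl)propan-1-ol | CC1(CCCO)CC1 | intermediate
10 | 3-(1-methylcyclopropyl)propanal | CC1(CCC=O)CC1 | intermediate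
11 | ethyl 2-(triphenylphosphoranylidene)propanoate | CCOC(=O)C(C)=P(c1ccccc1)(c1ccccc1)c1ccccc1 | starting material
12 | ethyl (2E)-2-methyl-5-(1-methylcyclopropyl)pent-2-enoate | CCOC(=O)/C(C)=C/CCC1(C)CC1 | intermediate
13 | triethylsilylperoxycarbenium ion from 7 | CC[Si](CC)(CC)O[O+]=C[C@@H](C)CO[Si](c1ccccc1)(c1ccccc1)C(C)(C)C | intermediate
14 | open-chain tertiary carbocation | CCOC(=O)/C(C)=C/CC[C+](C)CC[C@H](OO[Si](CC)(CC)CC)[C@@H](C)CO[Si](c1ccccc1)(c1ccccc1)C(C)(C)C | intermediate
15 | (3S,6R)-3-[(2S)-1-(tert-butyldiphenylsilyloxy)propan-2-yl]-6-[(3E)-5-ethoxy-4-methyl-5-oxopent-3-en-1-yl]-6-methyl-1,2-dioxane | CCOC(=O)/C(C)=C/CC[C@]1(C)CC[C@@H]([C@@H](C)CO[Si](c2ccccc2)(c2ccccc2)C(C)(C)C)OO1 | intermediate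
16 | (3S,6R)-3-[(2S)-1-(tert-butyldiphenylsilyloxy)propan-2-yl]-6-[(3E)-5-hydroxy-4-methylpent-3-en-1-yl]-6-methyl-1,2-dioxane | OC/C(C)=C/CC[C@]1(C)CC[C@@H]([C@@H](C)CO[Si](c2ccccc2)(c2ccccc2)C(C)(C)C)OO1 | intermediate
17 | (3S,6R)-3-[(2S)-1-(tert-butyldiphenylsilyloxy)propan-2-yl]-6-{2-[(2S,3S)-3-(hydroxymethyl)-3-methyloxiran-2-yl]ethyl}-6-methyl-1,2-dioxane | OC[C@]1(C)O[C@H]1CC[C@]2(C)CC[C@@H]([C@@H](C)CO[Si](c3ccccc3)(c3ccccc3)C(C)(C)C)OO2 | intermediate
18 | (3S,6R)-3-[(2S)-1-(tert-butyldiphenylsilyloxy)propan-2-yl]-6-{2-[(2S,3R)-3-formyl-3-methyloxiran-2-yl]ethyl}-6-methyl-1,2-dioxane | O=C[C@]1(C)O[C@H]1CC[C@]2(C)CC[C@@H]([C@@H](C)CO[Si](c3ccccc3)(c3ccccc3)C(C)(C)C)OO2 | intermediate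
19 | 2,6,6-trimethylcyclohex-1-ene-1-carbaldehyde | CC1=C(C=O)C(C)(C)CCC1 | starting material
20 | (2,6,6-trimethylcyclohex-1-en-1-yl)methanol | CC1=C(CO)C(C)(C)CCC1 | intermediate
21 | triphenyl[(2,6,6-trimethylcyclohex-1-en-1-yl)methyl]phosphonium bromide | CC1=C(C[P+](c2ccccc2)(c2ccccc2)c2ccccc2)C(C)(C)CCC1.[Br-] | intermediate
22 | triphenyl[(2,6,6-trimethylcyclohex-1-en-1-yl)methylidene]phosphorane | CC1=C(C=P(c2ccccc2)(c2ccccc2)c2ccccc2)C(C)(C)CCC1 | intermediate
23 | (3S,6R)-3-[(2S)-1-(tert-butyldiphenylsilyloxy)propan-2-yl]-6-methyl-6-{2-[(2S,3S)-3-methyl-3-[2-(2,6,6-trimethylcyclohex-1-en-1-yl)ethenyl]oxiran-2-yl]ethyl}-1,2-dioxane | CC1=C(C=C[C@]2(C)O[C@H]2CC[C@]3(C)CC[C@@H]([C@@H](C)CO[Si](c4ccccc4)(c4ccccc4)C(C)(C)C)OO3)C(C)(C)CCC1 | intermediate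
24 | (3S,6R)-3-[(2S)-1-(tert-butyldiphenylsilyloxy)propan-2-yl]-6-methyl-6-{2-[(2S,3S)-3-methyl-3-[2-(2,6,6-trimethylcyclohex-1-en-1-yl)ethyl]oxiran-2-yl]ethyl}-1,2-dioxane | CC1=C(CC[C@]2(C)O[C@H]2CC[C@]3(C)CC[C@@H]([C@@H](C)CO[Si](c4ccccc4)(c4ccccc4)C(C)(C)C)OO3)C(C)(C)CCC1 | intermediate
25 | (2S)-2-[(3S,6R)-6-methyl-6-{2-[(2S,3S)-3-methyl-3-[2-(2,6,6-trimethylcyclohex-1-en-1-yl)ethyl]oxiran-2-yl]ethyl}-1,2-dioxan-3-yl]propan-1-ol | CC1=C(CC[C@]2(C)O[C@H]2CC[C@]3(C)CC[C@@H]([C@@H](C)CO)OO3)C(C)(C)CCC1 | intermediate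
26 | (2R)-2-[(3S,6R)-6-methyl-6-{2-[(2S,3S)-3-methyl-3-[2-(2,6,6-trimethylcyclohex-1-en-1-yl)ethyl]oxiran-2-yl]ethyl}-1,2-dioxan-3-yl]propanal | CC1=C(CC[C@]2(C)O[C@H]2CC[C@]3(C)CC[C@@H]([C@@H](C)C=O)OO3)C(C)(C)CCC1 | intermediate
27 | (2R)-2-[(3S,6R)-6-methyl-6-{2-[(2S,3S)-3-methyl-3-[2-(2,6,6-trimethylcyclohex-1-en-1-yl)ethyl]oxiran-2-yl]ethyl}-1,2-dioxan-3-yl]propanoic acid | CC1=C(CC[C@]2(C)O[C@H]2CC[C@]3(C)CC[C@@H]([C@@H](C)C(=O)O)OO3)C(C)(C)CCC1 | target

**Step count.** Total: 18 steps. Longest linear sequence: 13 steps (steps 1–5, 9–12, 15–18).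

**Steps most likely to fail**

1. Step 9 (proposed new method). The cyclopropane σ-bond may react too slowly, so that ion 13 fragments by carbon-to-oxygen migration, or cation 14 loses a proton or takes up chloride before the ring closes. Facial selectivity of the closure at C6 may also be low. Fallback with known reaction types, setting out from 7 and coming back at 15: 7 is allylated with allyltrimethylsilane and SnCl4 (Hosomi–Sakurai reaction of the peroxycarbenium ion, same Felkin sense) to tert-butyl{[(2S,3S)-2-methyl-3-(triethylsilylperoxy)hex-5-en-1-yl]oxy}diphenylsilane F1. In parallel 8 is oxidised with Dess–Martin periodinane to 4-methylpent-4-enal F2 and olefinated with 11 to ethyl (2E)-2,6-dimethylhepta-2,6-dienoate F3. Cross-metathesis of F1 with excess F3 (second-generation Hoveyda–Grubbs catalyst) gives the trisubstituted alkene F4, whose geometry does not matter. Bu4NF/AcOH at 0 °C frees the hydroperoxide F5. Cycloperoxymercuration with Hg(OAc)2 and catalytic HClO4 (Markovnikov attack of the hydroperoxide at the trisubstituted carbon, six-membered ring) gives the organomercurial F6, and alkaline NaBH4 demercuration returns 15. This fallback gives no better control at C6, so the epimers would still have to be separated.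

2. Step 16. Steric shielding of the disubstituted alkene by the quaternary epoxide carbon and the trimethylcyclohexenyl ring may make hydrogen transfer from diimide so slow that the reagent disproportionates and conversion stalls. Fallback, setting out from 18 and coming back at 24: 18 is methylenated with Ph3P=CH2 to the vinyl epoxide F7. Hydroboration with 9-BBN gives the primary alkylborane F8, which is coupled in the same flask with 2,6,6-trimethylcyclohex-1-en-1-yl trifluoromethanesulfonate F9 (from 2,2,6-trimethylcyclohexanone, LiN(iPr)2 and PhNTf2) under Pd(dppf)Cl2 and K3PO4 (B-alkyl Suzuki–Miyaura coupling). This gives 24 directly and makes 21 unnecessary.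

3. Step 18. Acetic acid released from PhI(OAc)2 may open the trisubstituted epoxide, or the oxoammonium ion may attack the tetrasubstituted alkene during the slow oxidation of the aldehyde hydrate. Fallback, setting out from 25 and coming back at 27: 25 is oxidised with Dess–Martin periodinane and NaHCO3 only as far as aldehyde 26, which is isolated and oxidised with NaClO2 and NaH2PO4 in the presence of excess 2-methylbut-2-ene (Pinnick oxidation) to 27.

**Further compounds**

F1 | step 9 | tert-butyl{[(2S,3S)-2-methyl-3-(triethylsilylperoxy)hex-5-en-1-yl]oxy}diphenylsilane | C=CC[C@H](OO[Si](CC)(CC)CC)[C@@H](C)CO[Si](c1ccccc1)(c1ccccc1)C(C)(C)C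
F2 | step 9 | 4-methylpent-4-enal | C=C(C)CCC=O
F3 | step 9 | ethyl (2E)-2,6-dimethylhepta-2,6-dienoate | CCOC(=O)/C(C)=C/CCC(C)=C
F4 | step 9 | ethyl (2E,9S,10S)-11-(tert-butyldiphenylsilyloxy)-2,6,10-trimethyl-9-(triethylsilylperoxy)undeca-2,6-dienoate | CCOC(=O)/C(C)=C/CCC(C)=CC[C@H](OO[Si](CC)(CC)CC)[C@@H](C)CO[Si](c1ccccc1)(c1ccccc1)C(C)(C)C
F5 | step 9 | ethyl (2E,9S,10S)-11-(tert-butyldiphenylsilyloxy)-9-hydroperoxy-2,6,10-trimethylundeca-2,6-dienoate | CCOC(=O)/C(C)=C/CCC(C)=CC[C@H](OO)[C@@H](C)CO[Si](c1ccccc1)(c1ccccc1)C(C)(C)C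
F6 | step 9 | acetoxymercury derivative of 15 at C5 of the dioxane | CCOC(=O)/C(C)=C/CCC1(C)OO[C@H]([C@@H](C)CO[Si](c2ccccc2)(c2ccccc2)C(C)(C)C)CC1[Hg]OC(C)=O
F7 | step 16 | (3S,6R)-3-[(2S)-1-(tert-butyldiphenylsilyloxy)propan-2-yl]-6-{2-[(2S,3S)-3-ethenyl-3-methyloxiran-2-yl]ethyl}-6-methyl-1,2-dioxane | C=C[C@]1(C)O[C@H]1CC[C@]2(C)CC[C@@H]([C@@H](C)CO[Si](c3ccccc3)(c3ccccc3)C(C)(C)C)OO2
F8 | step 16 | B-alkyl-9-borabicyclo[3.3.1]nonane from F7 | B1(CC[C@]3(C)O[C@H]3CC[C@]4(C)CC[C@@H]([C@@H](C)CO[Si](c5ccccc5)(c5ccccc5)C(C)(C)C)OO4)C2CCCC1CCC2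
F9 | step 16 | 2,6,6-trimethylcyclohex-1-en-1-yl trifluoromethanesulfonate | CC1=C(OS(=O)(=O)C(F)(F)F)C(C)(C)CCC1
F0 | step 18 | none | none
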